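## The problem

Target 27 is a diaryl ether in which both benzene rings are hexasubstituted. Ring A is a methyl β-orsellinate core (C1 CO2Me, C2 Me, C3 O-aryl, C4 OH, C5 Me, C6 OH). Ring B carries C1' O-aryl, C2' CHO, C3' OH, C4' Cl, C5' Me and C6' CO2H. The ether oxygen therefore joins two aryl carbons that each have two ortho substituents, a congestion at which copper- or palladium-mediated etherification and SNAr displacement are poor. There is no stereocentre, so nothing has to be controlled stereochemically and every selectivity question is regiochemical. Ring B holds two one-carbon groups at different oxidation levels on either side of the ether carbon, and ring A holds a methyl ester that must stay an ester, so three carboxyl-derived carbons have to be kept apart. The chlorine lies between the C3' oxygen and the C5' methyl group, where electrophilic chlorination of an orcinol-type ring would face several competing activated positions. The salicylaldehyde unit (C2'/C3'), the aryl chloride and the electron-rich phenols exclude hydrogenolysis and strong oxidants late in the route. The feature that opens the structure is the run C1' (ether), C2' (formyl carbon), C3' (oxygen). A C1'–C2' aryne flanked by a C3' alkoxy group should take an oxygen nucleophile at C1' and a carbon electrophile at C2' under inductive control, and C6' can still be hydrogen at that stage, so the attacked carbon is unhindered.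

## Retrosynthesis

**27 to 26.** The last disconnection removes three O-alkyl groups: benzyl on O4 and O6 of ring A and methyl on O3'. Hydrogenolysis would endanger the C4'–Cl bond and the aldehyde. BCl3 cleaves aryl benzyl ethers and, through chelation to the C2' formyl group, the adjacent methyl ether, while the ring A methyl ester survives. Acid 26 has the complete carbon skeleton; the forward step only has to reach completion at the non-chelated C4 benzyl ether.

**26 to 25 to 24.** The C6'–CO2H bond is cut to the aryl iodide 25, and the C6'–I bond to the C–H compound 24. Formylation followed by oxidation at C6' was weighed against this. It would need the C2' carbon parked as an ester, which costs an ester exchange before reduction, or as a benzylic acetate, and a 2,6-dioxygenated benzylic acetate ionises under the Lewis acid. Carbonylation brings C6' in directly as the acid while C2' is already the aldehyde, so the two carbons never stand at the same oxidation level. C6' is the only unsubstituted carbon of ring B and is para to the C3' methoxy group, so the iodination has no regiochemical choice. The forward reactions must insert palladium into C–I and not C–Cl, and must tolerate two ortho substituents.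

**24 to 23 to 22.** No skeletal bond is cut here. The C2' aldehyde is traced through carbinol 23 to carboxylic acid 22, the form in which an aryne/CO2 coupling delivers that carbon. Borane distinguishes the free acid from the ring A methyl ester, and MnO2 returns the benzylic alcohol to the aldehyde.

**22 to 5, 16 and 17.** This is the key cut: the C1'–O bond and the C2'–CO2H bond are broken together, giving phenol 5, silylaryl triflate 16 and carbon dioxide 17. An Ullmann coupling would need a separately made 2-halobenzoate and would have to join a 2,6-disubstituted phenol to an ortho-substituted halide. The aryne is a far more reactive electrophile, has hydrogen at C6', and leaves its negative charge on the carbon that must carry the one-carbon group. The precursors are two penta- and tetrasubstituted arenes and a gas. The forward reaction must add the phenoxide only at C1' and must carboxylate the C2' anion before it finds a proton.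

**16 to 14 to 10 to 9.** The triflate oxygen of 16 is the phenol oxygen of 9. The C2'–Si bond is cut back to C–H between the two oxygens, where a carbamate on O1' and the C3' methoxy group direct lithiation together. An N-isopropyl carbamate is chosen because it can be removed with amine bases without loss of the ortho silyl group.

**9 to 7 to 6.** The phenol C–O bond of 9 is cut to a C–H bond of 2-chloro-3-methylanisole 7, made by methylation of commercial 2-chloro-3-methylphenol 6. Chlorination of 3-methoxy-5-methylphenol was considered and set aside, because three ring positions are doubly activated and the wanted one is the most crowded. In 7 the chlorine is already between oxygen and methyl, and iridium-catalysed borylation can only reach the one C–H that has no ortho neighbour, which is para to chlorine.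

**5 to 3 to 2 to 1.** The C3–O bond of ring A is cut to a C3–CHO bond (Baeyer–Villiger oxidation of aldehyde 3), and that to the C3–H bond of commercial methyl β-orsellinate 1, whose only free ring carbon is C3. The two phenols are benzylated between the two operations, which also makes the aldehyde electron-rich enough for aryl migration.

## Roads not taken

**Alternative 1:** Ring A is cut at C1–C2 and C4–C5, giving methyl 3-oxopentanoate A1 and the ring B α-aryloxycrotonate A2. In the forward sense sodium methoxide would add the α-carbon of A1 to the β-carbon of A2, and the γ-carbon of the keto ester would then close onto the crotonate ester to give the cyclohexanedione A3. Dehydrogenation would complete ring A.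
- Merits: the parent reaction without the aryloxy group is the classical construction of the β-orsellinate ring, so the ring-forming step has a direct precedent that the chosen key step lacks. The ether oxygen is attached to an open-chain sp2 carbon, not to a hindered arene, and the substitution pattern of ring A is built in.
- Weak points: A2 is a β-substituted acrylate with a donor oxygen on the α-carbon and a 2,6-disubstituted aryl group, so it is a poor and reversible Michael acceptor. A3 is one oxidation level below the arene and carries the aryloxy group as a potential leaving group, so aromatisation by loss of aryloxide from a dienolate competes with dehydrogenation and would return a resorcinol of type 1 without the ether. A2 also needs the complete hexasubstituted ring B to be assembled first in a linear sequence.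
- Comparison: this road is better in the precedent for its central step. The chosen plan sets against that two aromatic fragments made in three and five steps, no oxidation-level change on ring A, and an ether bond that cannot be lost again by elimination.

**Alternative 2:** Ring B is cut through C2'–C3', C1'–C6' and C3'–C4' into 4-chloro-3-methylcyclobutenone A4 and the ring A aryloxyalkyne A5. Heating would open A4 to a vinylketene; (2+2) addition to A5, two 4π openings and a 6π closure would give phenol A6.
- Merits: the positions of all ring B substituents follow from the connectivity of the partners, the chlorine needs no aromatic chlorination, and the C2' carbon arrives at the carbinol level. A6 corresponds to carbinol 23, so the borane reduction of the chosen route would be saved, and the reaction class is well known for alkoxyalkynes.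
- Weak points: A5 is an ynol ether of a hindered phenol that also carries a methyl ester, and the strongly basic eliminations that make such ethers conflict with the ester. A4 is an α-chloro enone prone to loss of HCl and to ketene dimerisation. The cascade needs heat, and A6 still lacks the C6' carboxyl, so the late C–H functionalisation remains, now beside a free C3' phenol.
- Comparison: the key step is of a proven class and one redox step shorter after it. Against this the chosen plan offers stable aromatic partners from commercial arenes and a key step at or below room temperature; the non-aromatic partners A4 and A5 would make the overall sequence longer.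

**Alternative 3:** Ring B is cut at C4'–C5' and C2'–C3', giving the 4-aryloxy-2-pyranone-5-carboxylate A7 and 2-chloro-1,1-dimethoxyethene A8. Inverse-demand Diels–Alder addition, loss of CO2 and loss of methanol would give benzoate A9.
- Merits: the C6' carboxyl is present from the start as a benzyl ester, the chlorine is placed by the dienophile, and the ether bond is made on a pyranone carbon by addition–elimination. After A9 only a formylation at C2' and one BCl3 operation would remain. This endgame is shorter than that of the chosen route and needs neither the redox adjustment at C2' nor the iodination and carbonylation at C6'; in the late stage this road is the better one.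
- Weak points: the aryloxy group at C4 is a donor on the diene and the C6 terminus carries a methyl group, so the cycloaddition is the slow, high-temperature case with a sensitive ketene acetal. The final formylation must take place between two oxygens on a ring deactivated by an ester and a chlorine, under a strong Lewis acid in the presence of three benzyl groups. A7 needs its own multistep preparation.
- Comparison: the chosen plan sets against the shorter endgame that the most crowded carbon–carbon bond (C2') is made in the same operation as the ether bond, on an unhindered aryne, and that both fragments are short. If the three-component step could not be realised, this road would be the next choice.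

Key step: step 9

Assumption: the diaryl ether axis of 27 does not give separable atropisomers, so 27 is treated as a single achiral compound.

## Route

Step 1
Reactants: 1 methyl 2,4-dihydroxy-3,6-dimethylbenzoate (methyl β-orsellinate)
Product: 2 methyl 5-formyl-2,4-dihydroxy-3,6-dimethylbenzoate
Conditions: Cl2CHOMe, TiCl4, CH2Cl2, 0 °C → rt; aq. HCl
Reagents that add atoms: dichloromethyl methyl ether COC(Cl)Cl; water O
Why: Rieche formylation: the titanium phenoxide of 1 is attacked at ring A C3 (locant 5 of the benzoate name), the only unsubstituted ring carbon, which is ortho to one hydroxyl and para to the other; aqueous work-up releases the aldehyde.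

Step 2
Reactants: 2 methyl 5-formyl-2,4-dihydroxy-3,6-dimethylbenzoate
Product: 3 methyl 2,4-bis(benzyloxy)-5-formyl-3,6-dimethylbenzoate
Conditions: BnBr, K2CO3, DMF, 60 °C
Reagents that add atoms: benzyl bromide BrCc1ccccc1
Why: Williamson etherification; both hydroxyls are hydrogen-bonded to ortho carbonyl groups, so carbonate in warm DMF is used, and the two benzyl ethers later fall together under BCl3.

Step 3
Reactants: 3 methyl 2,4-bis(benzyloxy)-5-formyl-3,6-dimethylbenzoate
Product: 5 methyl 2,4-bis(benzyloxy)-5-hydroxy-3,6-dimethylbenzoate, via aryl formate 4 (not isolated)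
Conditions: mCPBA, CH2Cl2, rt; then K2CO3 (cat.), MeOH, rt
Reagents that add atoms: 3-chloroperoxybenzoic acid O=C(OO)c1cccc(Cl)c1
Why: Baeyer–Villiger (Dakin-type) oxidation: the aryl group, with benzyloxy groups ortho and para to the migrating carbon, migrates in preference to hydride and gives formate 4; catalytic carbonate in methanol passes the formyl group to the solvent and frees the phenol at ring A C3.

Step 4
Reactants: 6 2-chloro-3-methylphenol
Product: 7 2-chloro-1-methoxy-3-methylbenzene
Conditions: MeI, K2CO3, acetone, reflux
Reagents that add atoms: iodomethane CI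
Why: Williamson O-methylation; the methyl ether is the small, inductively withdrawing group that later steers the aryne and is finally cleaved by chelation next to the formyl group.

Step 5
Reactants: 7 2-chloro-1-methoxy-3-methylbenzene
Product: 9 4-chloro-3-methoxy-5-methylphenol, via aryl pinacol boronate 8 (not isolated)
Conditions: [Ir(OMe)(cod)]2 (cat.), 4,4'-di-tert-butyl-2,2'-bipyridine (cat.), B2pin2, THF, 80 °C; then H2O2, aq. NaOH, 0 °C → rt
Reagents that add atoms: hydrogen peroxide OO
Why: Iridium-catalysed C–H borylation is governed by sterics: only the ring hydrogen meta to both methoxy and methyl has no ortho neighbour, so boron enters para to chlorine; alkaline peroxide oxidation of the C–B bond then gives the phenol, which places chlorine between methoxy and methyl without any electrophilic chlorination.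

Step 6
Reactants: 9 4-chloro-3-methoxy-5-methylphenol
Product: 10 4-chloro-3-methoxy-5-methylphenyl N-(propan-2-yl)carbamate
Conditions: i-PrNCO, Et3N (cat.), CH2Cl2, rt
Reagents that add atoms: isopropyl isocyanate CC(C)N=C=O
Why: Base-catalysed addition of the phenol to the isocyanate gives an N-monoalkyl carbamate, a directing group for ortho-lithiation that can later be removed under mild amine conditions.

Step 7
Reactants: 10 4-chloro-3-methoxy-5-methylphenyl N-(propan-2-yl)carbamate
Product: 14 4-chloro-3-methoxy-5-methyl-2-(trimethylsilyl)phenyl N-(propan-2-yl)carbamate, via N-silyl carbamate 11 (not isolated), via aryllithium 12 (not isolated), via bis-silyl carbamate 13 (not isolated)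
Conditions: TBSOTf, TMEDA, Et2O, 0 °C → rt; n-BuLi, TMEDA, −78 °C; TMSCl, −78 °C → rt; aq. NaHSO4
Reagents that add atoms: chlorotrimethylsilane C[Si](C)(C)Cl
Why: Directed ortho-metalation: after in situ N-silylation to 11, n-BuLi/TMEDA removes the proton between the carbamate and methoxy oxygens (cooperative directing effect; the other ortho position is flanked by methyl and is less acidic) to give 12, which is C-silylated to 13 at −78 °C before anionic Fries rearrangement can set in; the N–Si bond is hydrolysed on acidic work-up.

Step 8
Reactants: 14 4-chloro-3-methoxy-5-methyl-2-(trimethylsilyl)phenyl N-(propan-2-yl)carbamate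
Product: 16 4-chloro-3-methoxy-5-methyl-2-(trimethylsilyl)phenyl trifluoromethanesulfonate, via silylphenol 15 (not isolated)
Conditions: DBU, Et2NH, MeCN, 40 °C; then PhNTf2, rt
Reagents that add atoms: N-phenylbis(trifluoromethanesulfonimide) O=S(=O)(N(c1ccccc1)S(=O)(=O)C(F)(F)F)C(F)(F)F
Why: DBU removes the carbamate N–H and the aryloxide leaves by E1cB elimination, the isocyanate being trapped by diethylamine; phenoxide 15 is triflated in the same flask, a sequence of the kind that leaves an ortho C–Si bond intact.

Step 9
Reactants: 5 methyl 2,4-bis(benzyloxy)-5-hydroxy-3,6-dimethylbenzoate; 16 4-chloro-3-methoxy-5-methyl-2-(trimethylsilyl)phenyl trifluoromethanesulfonate; 17 carbon dioxide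
Product: 22 methyl 2,4-bis(benzyloxy)-5-(2-carboxy-4-chloro-3-methoxy-5-methylphenoxy)-3,6-dimethylbenzoate, via potassium phenoxide 18 (not isolated), via aryne 19 (not isolated), via arylpotassium 20 (not isolated), via potassium carboxylate 21 (not isolated)
Conditions: 5, KH, THF, 0 °C; CO2 (1 atm); then 16, KF, 18-crown-6, 0 °C → rt; aq. HCl
Reagents that add atoms: none
Why: Proposed new method: KH converts 5 into phenoxide 18 with H2 as the only by-product, so no O–H donor remains; fluoride removes the trimethylsilyl group of 16 with loss of triflate to give aryne 19; 18 adds at C1', the aryne carbon remote from the C3' methoxy group, because the inductively withdrawing C–O bond distorts the aryne toward attack there and stabilises the charge at C2' in arylpotassium 20; 20 is carboxylated by dissolved CO2 to 21, which acid converts into 22. The closest known reaction types are the fluoride-induced three-component coupling of arynes, amines and CO2 to anthranilic acids, the aryne O-arylation of hindered phenols, and the capture of the same kind of ortho-aryloxy aryl anion by a neighbouring ester in the aryne synthesis of xanthones; CO2 capture after phenoxide addition has not been shown. No ring is closed and no stereocentre is formed. The step needs regioselective addition, secured by the C3' methoxy group and by C6' being unsubstituted so that the hindered phenoxide meets an open carbon. It also needs carboxylation to outrun protonation, secured by the proton-free phenoxide, by THF in place of acetonitrile and by a CO2-saturated solution. Carbonate formation from 18 and CO2 is reversible and is disfavoured by the two ortho substituents of 18. Anion 20 is a 2,6-dioxygenated aryl anion of the type that carboxylates readily, and acid 22 can be separated from neutral by-products by bicarbonate extraction.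

Step 10
Reactants: 22 methyl 2,4-bis(benzyloxy)-5-(2-carboxy-4-chloro-3-methoxy-5-methylphenoxy)-3,6-dimethylbenzoate
Product: 23 methyl 2,4-bis(benzyloxy)-5-[4-chloro-2-(hydroxymethyl)-3-methoxy-5-methylphenoxy]-3,6-dimethylbenzoate
Conditions: BH3·SMe2, THF, 0 → 50 °C; MeOH, then aq. work-up
Reagents that add atoms: none
Why: Borane reduces a free carboxylic acid through its acyloxyborane much faster than an ester, so the C2' acid goes to the carbinol while the hindered ring A methyl ester, the ethers and the aryl chloride remain.

Step 11
Reactants: 23 methyl 2,4-bis(benzyloxy)-5-[4-chloro-2-(hydroxymethyl)-3-methoxy-5-methylphenoxy]-3,6-dimethylbenzoate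
Product: 24 methyl 2,4-bis(benzyloxy)-5-(4-chloro-2-formyl-3-methoxy-5-methylphenoxy)-3,6-dimethylbenzoate
Conditions: MnO2, CH2Cl2, rt
Reagents that add atoms: none
Why: MnO2 oxidises benzylic alcohols selectively and stops at the aldehyde; nothing else in 23 is oxidisable under these neutral conditions.

Step 12
Reactants: 24 methyl 2,4-bis(benzyloxy)-5-(4-chloro-2-formyl-3-methoxy-5-methylphenoxy)-3,6-dimethylbenzoate
Product: 25 methyl 2,4-bis(benzyloxy)-5-(4-chloro-2-formyl-6-iodo-3-methoxy-5-methylphenoxy)-3,6-dimethylbenzoate
Conditions: N-iodosuccinimide, CF3CO2H, MeCN, rt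
Reagents that add atoms: N-iodosuccinimide O=C1CCC(=O)N1I
Why: Electrophilic aromatic iodination with acid-activated N-iodosuccinimide at C6', the only unsubstituted carbon of ring B, para to the C3' methoxy group, ortho to the ether oxygen and the methyl group and meta to the formyl group; ring A has no free position and the benzyl phenyl rings are not activated.

Step 13
Reactants: 25 methyl 2,4-bis(benzyloxy)-5-(4-chloro-2-formyl-6-iodo-3-methoxy-5-methylphenoxy)-3,6-dimethylbenzoate
Product: 26 2-[2,4-bis(benzyloxy)-5-(methoxycarbonyl)-3,6-dimethylphenoxy]-5-chloro-3-formyl-4-methoxy-6-methylbenzoic acid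
Conditions: Pd(OAc)2 (cat.), 1,1'-bis(diphenylphosphino)ferrocene (cat.), CO (1 atm), KOAc, DMSO/H2O, 70 °C; aq. HCl
Reagents that add atoms: carbon monoxide [C-]#[O+]; water O
Why: Palladium-catalysed hydroxycarbonylation (Heck carbonylation): zerovalent palladium inserts into the C–I bond in preference to C–Cl, CO inserts and the acylpalladium is hydrolysed; C6' thus enters directly at the acid level while the C2' aldehyde is untouched, so the two one-carbon groups never need to be told apart.

Step 14
Reactants: 26 2-[2,4-bis(benzyloxy)-5-(methoxycarbonyl)-3,6-dimethylphenoxy]-5-chloro-3-formyl-4-methoxy-6-methylbenzoic acid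
Product: 27 5-chloro-2-[2,4-dihydroxy-5-(methoxycarbonyl)-3,6-dimethylphenoxy]-3-formyl-4-hydroxy-6-methylbenzoic acid (CNP0210944.0)
Conditions: BCl3, CH2Cl2, −78 → 0 °C; aq. work-up
Reagents that add atoms: none
Why: BCl3 cleaves aryl benzyl ethers by O-complexation and chloride attack at the benzylic carbon, and demethylates the C3' ether through a six-membered boron chelate with the adjacent formyl group; the methyl ester, acid, aldehyde, aryl chloride and diaryl ether are expected to be inert at 0 °C, and since both rings are fully substituted no ring carbon is open to benzylation.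

## Compound list

1 | methyl 2,4-dihydroxy-3,6-dimethylbenzoate (methyl β-orsellinate) | COC(=O)c1c(C)cc(O)c(C)c1O | starting material
2 | methyl 5-formyl-2,4-dihydroxy-3,6-dimethylbenzoate | COC(=O)c1c(C)c(C=O)c(O)c(C)c1O | intermediate
3 | methyl 2,4-bis(benzyloxy)-5-formyl-3,6-dimethylbenzoate | COC(=O)c1c(C)c(C=O)c(OCc2ccccc2)c(C)c1OCc1ccccc1 | intermediate
4 | methyl 2,4-bis(benzyloxy)-5-(formyloxy)-3,6-dimethylbenzoate | COC(=O)c1c(C)c(OC=O)c(OCc2ccccc2)c(C)c1OCc1ccccc1 | intermediate (not isolated)
5 | methyl 2,4-bis(benzyloxy)-5-hydroxy-3,6-dimethylbenzoate | COC(=O)c1c(C)c(O)c(OCc2ccccc2)c(C)c1OCc1ccccc1 | intermediate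
6 | 2-chloro-3-methylphenol | Cc1cccc(O)c1Cl | starting material
7 | 2-chloro-1-methoxy-3-methylbenzene | COc1cccc(C)c1Cl | intermediate
8 | 2-(4-chloro-3-methoxy-5-methylphenyl)-4,4,5,5-tetramethyl-1,3,2-dioxaborolane | COc1cc(B2OC(C)(C)C(C)(C)O2)cc(C)c1Cl | intermediate (not isolated)
9 | 4-chloro-3-methoxy-5-methylphenol | COc1cc(O)cc(C)c1Cl | intermediate
10 | 4-chloro-3-methoxy-5-methylphenyl N-(propan-2-yl)carbamate | COc1cc(OC(=O)NC(C)C)cc(C)c1Cl | intermediate
11 | 4-chloro-3-methoxy-5-methylphenyl N-[tert-butyl(dimethyl)silyl]-N-(propan-2-yl)carbamate | COc1cc(OC(=O)N(C(C)C)[Si](C)(C)C(C)(C)C)cc(C)c1Cl | intermediate (not isolated)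
12 | 4-chloro-2-lithio-3-methoxy-5-methylphenyl N-[tert-butyl(dimethyl)silyl]-N-(propan-2-yl)carbamate | COc1c([Li])c(OC(=O)N(C(C)C)[Si](C)(C)C(C)(C)C)cc(C)c1Cl | intermediate (not isolated)
13 | 4-chloro-3-methoxy-5-methyl-2-(trimethylsilyl)phenyl N-[tert-butyl(dimethyl)silyl]-N-(propan-2-yl)carbamate | COc1c([Si](C)(C)C)c(OC(=O)N(C(C)C)[Si](C)(C)C(C)(C)C)cc(C)c1Cl | intermediate (not isolated)
14 | 4-chloro-3-methoxy-5-methyl-2-(trimethylsilyl)phenyl N-(propan-2-yl)carbamate | COc1c([Si](C)(C)C)c(OC(=O)NC(C)C)cc(C)c1Cl | intermediate
15 | 4-chloro-3-methoxy-5-methyl-2-(trimethylsilyl)phenol (formed as its DBU salt) | COc1c([Si](C)(C)C)c(O)cc(C)c1Cl | intermediate (not isolated)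
16 | 4-chloro-3-methoxy-5-methyl-2-(trimethylsilyl)phenyl trifluoromethanesulfonate | COc1c([Si](C)(C)C)c(OS(=O)(=O)C(F)(F)F)cc(C)c1Cl | intermediate
17 | carbon dioxide | O=C=O | starting material
18 | potassium 2,4-bis(benzyloxy)-5-(methoxycarbonyl)-3,6-dimethylphenoxide | COC(=O)c1c(C)c([O-])c(OCc2ccccc2)c(C)c1OCc1ccccc1.[K+] | intermediate (not isolated)
19 | 4-chloro-3-methoxy-5-methylbenzyne (4-chloro-3-methoxy-5-methyl-1,2-didehydrobenzene) | COC1=C(Cl)C(C)=CC#C1 | intermediate (not isolated)
20 | {2-[2,4-bis(benzyloxy)-5-(methoxycarbonyl)-3,6-dimethylphenoxy]-5-chloro-6-methoxy-4-methylphenyl}potassium | COC(=O)c1c(C)c(Oc2cc(C)c(Cl)c(OC)c2[K])c(OCc2ccccc2)c(C)c1OCc1ccccc1 | intermediate (not isolated)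
21 | potassium 2-[2,4-bis(benzyloxy)-5-(methoxycarbonyl)-3,6-dimethylphenoxy]-5-chloro-6-methoxy-4-methylbenzoate | COC(=O)c1c(C)c(Oc2cc(C)c(Cl)c(OC)c2C(=O)[O-])c(OCc2ccccc2)c(C)c1OCc1ccccc1.[K+] | intermediate (not isolated)
22 | methyl 2,4-bis(benzyloxy)-5-(2-carboxy-4-chloro-3-methoxy-5-methylphenoxy)-3,6-dimethylbenzoate | COC(=O)c1c(C)c(Oc2cc(C)c(Cl)c(OC)c2C(=O)O)c(OCc2ccccc2)c(C)c1OCc1ccccc1 | intermediate
23 | methyl 2,4-bis(benzyloxy)-5-[4-chloro-2-(hydroxymethyl)-3-methoxy-5-methylphenoxy]-3,6-dimethylbenzoate | COC(=O)c1c(C)c(Oc2cc(C)c(Cl)c(OC)c2CO)c(OCc2ccccc2)c(C)c1OCc1ccccc1 | intermediate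
24 | methyl 2,4-bis(benzyloxy)-5-(4-chloro-2-formyl-3-methoxy-5-methylphenoxy)-3,6-dimethylbenzoate | COC(=O)c1c(C)c(Oc2cc(C)c(Cl)c(OC)c2C=O)c(OCc2ccccc2)c(C)c1OCc1ccccc1 | intermediate
25 | methyl 2,4-bis(benzyloxy)-5-(4-chloro-2-formyl-6-iodo-3-methoxy-5-methylphenoxy)-3,6-dimethylbenzoate | COC(=O)c1c(C)c(Oc2c(I)c(C)c(Cl)c(OC)c2C=O)c(OCc2ccccc2)c(C)c1OCc1ccccc1 | intermediate
26 | 2-[2,4-bis(benzyloxy)-5-(methoxycarbonyl)-3,6-dimethylphenoxy]-5-chloro-3-formyl-4-methoxy-6-methylbenzoic acid | COC(=O)c1c(C)c(Oc2c(C(=O)O)c(C)c(Cl)c(OC)c2C=O)c(OCc2ccccc2)c(C)c1OCc1ccccc1 | intermediate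
27 | 5-chloro-2-[2,4-dihydroxy-5-(methoxycarbonyl)-3,6-dimethylphenoxy]-3-formyl-4-hydroxy-6-methylbenzoic acid (CNP0210944.0) | COC(=O)c1c(C)c(Oc2c(C=O)c(O)c(Cl)c(C)c2C(=O)O)c(O)c(C)c1O | target

## Step count and least certain steps

Total: 14 steps. Longest linear sequence: 11 steps (6 to 27 through steps 4 to 14); the ring A branch (steps 1 to 3) joins at step 9.

**Step 9 (key step, proposed new method).** Three processes could divert it:
- Protonation of the C2' aryl anion before it meets CO2, either by adventitious proton sources or by internal proton transfer from the ring A methyl group ortho to the ester or from a benzylic OCH2.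
- Sequestration of the phenoxide as its carbonate, followed by attack on the aryne through a carbonate oxygen and acyl transfer.
- Arylation of the product carboxylate by excess aryne.

The fallback makes the two bonds in separate known steps. From 5 and 16, the two-component aryne O-arylation of a phenol (CsF, MeCN, rt, with the phenol as proton source) should give methyl 2,4-bis(benzyloxy)-5-(4-chloro-3-methoxy-5-methylphenoxy)-3,6-dimethylbenzoate F1 with the same regiochemistry. Iodination (N-iodosuccinimide, CF3CO2H, MeCN) para to the methoxy group, at C6', would give methyl 2,4-bis(benzyloxy)-5-(4-chloro-2-iodo-5-methoxy-3-methylphenoxy)-3,6-dimethylbenzoate F2. Rieche formylation (Cl2CHOMe, SnCl4, CH2Cl2, −78 → 0 °C) at C2', by then the only free ring carbon, leads to 25, where the route is rejoined. Carbon dioxide is no longer used and steps 10 to 12 are bypassed.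

**Step 12 (iodination).** Substitution at a doubly flanked carbon of a ring deactivated by the formyl group may be slow, and forcing with acid risks loss of benzyl groups. The fallback moves the halogenation ahead of the oxidation. Carbinol 23 is acetylated (Ac2O, pyridine) to methyl 5-[2-(acetoxymethyl)-4-chloro-3-methoxy-5-methylphenoxy]-2,4-bis(benzyloxy)-3,6-dimethylbenzoate F3. The more electron-rich ring is iodinated under mild conditions to methyl 5-[2-(acetoxymethyl)-4-chloro-6-iodo-3-methoxy-5-methylphenoxy]-2,4-bis(benzyloxy)-3,6-dimethylbenzoate F4. Methanolysis (K2CO3, MeOH) gives methyl 2,4-bis(benzyloxy)-5-[4-chloro-2-(hydroxymethyl)-6-iodo-3-methoxy-5-methylphenoxy]-3,6-dimethylbenzoate F5, and MnO2 oxidation returns to 25.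

**Step 13 (hydroxycarbonylation).** CO insertion and hydrolysis at a di-ortho-substituted arylpalladium may be slow, so that reductive loss of iodine takes over. The fallback replaces palladium by a polar organometallic carboxylation. Aldehyde 25 is protected (ethylene glycol, TsOH, toluene, reflux) as methyl 2,4-bis(benzyloxy)-5-[4-chloro-2-(1,3-dioxolan-2-yl)-6-iodo-3-methoxy-5-methylphenoxy]-3,6-dimethylbenzoate F6. Iodine–magnesium exchange (i-PrMgCl·LiCl, THF, −20 °C), which a hindered methyl ester tolerates, and quenching with CO2 give 2-[2,4-bis(benzyloxy)-5-(methoxycarbonyl)-3,6-dimethylphenoxy]-5-chloro-3-(1,3-dioxolan-2-yl)-4-methoxy-6-methylbenzoic acid F7. Aqueous HCl in THF removes the acetal and returns to 26.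

**Step 14 (global deprotection).** Cleavage of the non-chelated C4 benzyl ether may lag behind the chelation-assisted cleavages, and prolonged exposure to BCl3 may begin to attack the methyl ester. The fallback splits the operation into two steps of different mechanism. Acidolysis of 26 (CF3CO2H with pentamethylbenzene as cation scavenger, rt) removes both benzyl groups and gives 5-chloro-2-[2,4-dihydroxy-5-(methoxycarbonyl)-3,6-dimethylphenoxy]-3-formyl-4-methoxy-6-methylbenzoic acid F8. Chelation-controlled demethylation ortho to the formyl group (MgI2·OEt2, toluene, warm) then gives 27.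

## Further compounds

F1 | step 9 | methyl 2,4-bis(benzyloxy)-5-(4-chloro-3-methoxy-5-methylphenoxy)-3,6-dimethylbenzoate | COC(=O)c1c(C)c(Oc2cc(C)c(Cl)c(OC)c2)c(OCc2ccccc2)c(C)c1OCc1ccccc1
F2 | step 9 | methyl 2,4-bis(benzyloxy)-5-(4-chloro-2-iodo-5-methoxy-3-methylphenoxy)-3,6-dimethylbenzoate | COC(=O)c1c(C)c(Oc2cc(OC)c(Cl)c(C)c2I)c(OCc2ccccc2)c(C)c1OCc1ccccc1
F3 | step 12 | methyl 5-[2-(acetoxymethyl)-4-chloro-3-methoxy-5-methylphenoxy]-2,4-bis(benzyloxy)-3,6-dimethylbenzoate | COC(=O)c1c(C)c(Oc2cc(C)c(Cl)c(OC)c2COC(C)=O)c(OCc2ccccc2)c(C)c1OCc1ccccc1
F4 | step 12 | methyl 5-[2-(acetoxymethyl)-4-chloro-6-iodo-3-methoxy-5-methylphenoxy]-2,4-bis(benzyloxy)-3,6-dimethylbenzoate | COC(=O)c1c(C)c(Oc2c(I)c(C)c(Cl)c(OC)c2COC(C)=O)c(OCc2ccccc2)c(C)c1OCc1ccccc1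
F5 | step 12 | methyl 2,4-bis(benzyloxy)-5-[4-chloro-2-(hydroxymethyl)-6-iodo-3-methoxy-5-methylphenoxy]-3,6-dimethylbenzoate | COC(=O)c1c(C)c(Oc2c(I)c(C)c(Cl)c(OC)c2CO)c(OCc2ccccc2)c(C)c1OCc1ccccc1
F6 | step 13 | methyl 2,4-bis(benzyloxy)-5-[4-chloro-2-(1,3-dioxolan-2-yl)-6-iodo-3-methoxy-5-methylphenoxy]-3,6-dimethylbenzoate | COC(=O)c1c(C)c(Oc2c(I)c(C)c(Cl)c(OC)c2C2OCCO2)c(OCc2ccccc2)c(C)c1OCc1ccccc1
F7 | step 13 | 2-[2,4-bis(benzyloxy)-5-(methoxycarbonyl)-3,6-dimethylphenoxy]-5-chloro-3-(1,3-dioxolan-2-yl)-4-methoxy-6-methylbenzoic acid | COC(=O)c1c(C)c(Oc2c(C(=O)O)c(C)c(Cl)c(OC)c2C2OCCO2)c(OCc2ccccc2)c(C)c1OCc1ccccc1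
F8 | step 14 | 5-chloro-2-[2,4-dihydroxy-5-(methoxycarbonyl)-3,6-dimethylphenoxy]-3-formyl-4-methoxy-6-methylbenzoic acid | COC(=O)c1c(C)c(Oc2c(C(=O)O)c(C)c(Cl)c(OC)c2C=O)c(O)c(C)c1O
A1 | alternative 1 | methyl 3-oxopentanoate | CCC(=O)CC(=O)OC
A2 | alternative 1 | methyl 2-[3-(benzyloxy)-6-(tert-butoxycarbonyl)-4-chloro-2-(1,3-dioxolan-2-yl)-5-methylphenoxy]but-2-enoate (alkene geometry not specified) | CC=C(Oc1c(C2OCCO2)c(OCc2ccccc2)c(Cl)c(C)c1C(=O)OC(C)(C)C)C(=O)OC
A3 | alternative 1 | methyl 5-[3-(benzyloxy)-6-(tert-butoxycarbonyl)-4-chloro-2-(1,3-dioxolan-2-yl)-5-methylphenoxy]-3,6-dimethyl-2,4-dioxocyclohexane-1-carboxylate (mixture of diastereomers and enol tautomers) | COC(=O)C1C(C)C(Oc2c(C3OCCO3)c(OCc3ccccc3)c(Cl)c(C)c2C(=O)OC(C)(C)C)C(=O)C(C)C1=O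
A4 | alternative 2 | 4-chloro-3-methylcyclobut-2-en-1-one (racemic) | O=C1C=C(C)C1Cl
A5 | alternative 2 | methyl 2,4-bis(benzyloxy)-5-{[3-(tert-butyldimethylsilyloxy)prop-1-yn-1-yl]oxy}-3,6-dimethylbenzoate | COC(=O)c1c(C)c(OC#CCO[Si](C)(C)C(C)(C)C)c(OCc2ccccc2)c(C)c1OCc1ccccc1
A6 | alternative 2 | methyl 2,4-bis(benzyloxy)-5-[2-(tert-butyldimethylsilyloxymethyl)-4-chloro-3-hydroxy-5-methylphenoxy]-3,6-dimethylbenzoate | COC(=O)c1c(C)c(Oc2cc(C)c(Cl)c(O)c2CO[Si](C)(C)C(C)(C)C)c(OCc2ccccc2)c(C)c1OCc1ccccc1
A7 | alternative 3 | benzyl 4-[2,4-bis(benzyloxy)-5-(methoxycarbonyl)-3,6-dimethylphenoxy]-6-methyl-2-oxo-2H-pyran-5-carboxylate | Cc1oc(=O)cc(Oc2c(C)c(C(=O)OC)c(OCc3ccccc3)c(C)c2OCc2ccccc2)c1C(=O)OCc1ccccc1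
A8 | alternative 3 | 2-chloro-1,1-dimethoxyethene | COC(=CCl)OC
A9 | alternative 3 | benzyl 2-[2,4-bis(benzyloxy)-5-(methoxycarbonyl)-3,6-dimethylphenoxy]-5-chloro-4-methoxy-6-methylbenzoate | COc1c(Cl)c(C)c(C(=O)OCc2ccccc2)c(Oc2c(C)c(C(=O)OC)c(OCc3ccccc3)c(C)c2OCc2ccccc2)c1
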